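**Strategy.** The labdane decalin is disconnected at its ring-fusion bond C5–C10 (labdane numbering: the CH carbon beside the gem-dimethyl carbon and the methyl-bearing quaternary carbon), the one bond shared by rings A and B. In the precursor, an acyclic Sharpless epoxy alcohol carrying an enone, both carbons are electrophilic. Cp2TiCl opens the epoxide to a tertiary C10 radical that adds 6-exo to the enone β-carbon C5: ring A closes and both fusion stereocentres are set, relayed from the epoxide-derived carbinol. Glycol cleavage and aldol condensation then close ring B, a suprafacial Claisen shift moves oxygen at C7 to carbon at C9 and places the C7=C8 alkene, and chain extension with double malonylation finishes.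

Key step: step 6

Remarks on the chemistry (labdane numbering is used for atoms throughout):
- Assumption: in the favoured transition state of step 6 the titanoxy group on C9 lies anti to the forming bond. This fixes D-(−)-diethyl tartrate for step 5; the mirror-image tartrate would serve if the facial preference proved opposite.
- Any Z ester from step 2 may be carried along, because step 5 fixes the same C9 configuration from either alkene geometry and C10 becomes a planar radical in step 6.

Step 1
Reactants: 1 isobutyronitrile; 2 2-(3-chloropropyl)-2-methyl-1,3-dioxolane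
Product: 4 2,2-dimethyl-6-oxoheptanenitrile, via ketal nitrile 3 (not isolated)
Conditions: LiN(i-Pr)2, THF, −78 °C; 2, NaI (cat.), DMPU, −78 °C to rt; then 2 M HCl, THF, rt
Reagents that add atoms: water, O
Why: SN2 alkylation of the lithiated nitrile builds the quaternary gem-dimethyl carbon C4, and acid hydrolysis of the dioxolane in the work-up frees the methyl ketone that becomes C10.

Step 2
Reactants: 4 2,2-dimethyl-6-oxoheptanenitrile; 5 triethyl phosphonoacetate
Product: 6 ethyl (2E)-7-cyano-3,7-dimethyloct-2-enoate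
Conditions: NaH, THF, 0 °C to reflux
Reagents that add atoms: none
Why: Horner–Wadsworth–Emmons olefination of the methyl ketone should give mainly the E ester, and the nitrile, having no α-hydrogen, is inert.

Step 3
Reactants: 6 ethyl (2E)-7-cyano-3,7-dimethyloct-2-enoate
Product: 7 (6E)-8-hydroxy-2,2,6-trimethyloct-6-enal
Conditions: i-Bu2AlH (4.5 equiv), CH2Cl2, −78 to 0 °C; then 1 M HCl
Reagents that add atoms: water, O
Why: i-Bu2AlH reduces the conjugated ester to the allylic alcohol and stops at the N-aluminio imine of the hindered nitrile, which hydrolyses to the neopentyl aldehyde (C5) on acidic work-up.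

Step 4
Reactants: 7 (6E)-8-hydroxy-2,2,6-trimethyloct-6-enal; 8 diethyl (2-oxobutyl)phosphonate
Product: 9 (4E,10E)-12-hydroxy-6,6,10-trimethyldodeca-4,10-dien-3-one
Conditions: LiCl, i-Pr2NEt, MeCN, rt
Reagents that add atoms: none
Why: Masamune–Roush Horner–Wadsworth–Emmons olefination of the non-enolisable aldehyde should give the E enone (C5=C6–C7(=O)–C8–C17) and tolerates the free allylic alcohol.

Step 5
Reactants: 9 (4E,10E)-12-hydroxy-6,6,10-trimethyldodeca-4,10-dien-3-one
Product: 10 (4E)-9-[(2R,3R)-3-(hydroxymethyl)-2-methyloxiran-2-yl]-6,6-dimethylnon-4-en-3-one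
Conditions: Ti(OiPr)4 (10 mol%), D-(−)-diethyl tartrate (12 mol%), t-BuOOH, 4 Å MS, CH2Cl2, −20 °C
Reagents that add atoms: tert-butyl hydroperoxide, CC(C)(C)OO
Why: Katsuki–Sharpless asymmetric epoxidation of the geraniol-type allylic alcohol, in which the D-tartrate ligand directs oxygen to the face giving the (2R,3R)-epoxide (C9 and C10) while the electron-poor enone is untouched.

Step 6
Reactants: 10 (4E)-9-[(2R,3R)-3-(hydroxymethyl)-2-methyloxiran-2-yl]-6,6-dimethylnon-4-en-3-one
Product: 11 1-{(1S,2S)-2-[(1S)-1,2-dihydroxyethyl]-2,6,6-trimethylcyclohexyl}butan-2-one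
Conditions: Cp2TiCl2 (20 mol%), Mn powder, 2,4,6-collidine·HCl, THF, rt, slow addition of 10
Reagents that add atoms: none
Why: Cp2TiCl (trivalent titanium), formed in the flask from Cp2TiCl2 and Mn, opens the epoxide by single-electron transfer at the tertiary C–O bond to give the β-titanoxy tertiary radical at C10, which adds to the enone β-carbon C5 and is then reduced to a titanium enolate that collidinium chloride protonates, so that two electrophilic carbons are joined. The closest known reaction type is the Nugent–RajanBabu epoxide-opening radical cyclization onto α,β-unsaturated carbonyl compounds in Gansäuer's catalytic version. Ring A closes in the 6-exo-trig mode through a chair with the enone arm equatorial. At C10 the branched titanoxy-glycol carbon should take the equatorial site because an axial branch would meet the axial methyl on C4, which leaves the C10 methyl axial and trans to H-5; the absolute sense at C10 and C5 is relayed from the Sharpless-derived C9 centre, whose titanoxy group should lie anti to the forming bond. The step needs tertiary-selective C–O homolysis (secured by the trisubstituted epoxide), cyclization faster than radical reduction (gem-dimethyl tether, polarity-matched enone, low Cp2TiCl concentration) and facial control (C9); any minor diastereomer would be a separable single enantiomer.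

Step 7
Reactants: 11 1-{(1S,2S)-2-[(1S)-1,2-dihydroxyethyl]-2,6,6-trimethylcyclohexyl}butan-2-one
Product: 12 (1S,2S)-1,3,3-trimethyl-2-(2-oxobutyl)cyclohexane-1-carbaldehyde
Conditions: NaIO4, THF/H2O, 0 °C to rt
Reagents that add atoms: none
Why: Periodate glycol cleavage removes the auxiliary carbinol carbon as formaldehyde and unveils the non-epimerisable quaternary aldehyde C9 without touching C5 or C10.

Step 8
Reactants: 12 (1S,2S)-1,3,3-trimethyl-2-(2-oxobutyl)cyclohexane-1-carbaldehyde
Product: 13 (4aR,8aS)-3,4a,8,8-tetramethyl-4a,5,6,7,8,8a-hexahydronaphthalen-2(1H)-one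
Conditions: p-TsOH·H2O (10 mol%), toluene, 110 °C, Dean–Stark
Reagents that add atoms: none
Why: Intramolecular aldol condensation (the ring-closing half of a Robinson annulation) closes ring B at C8–C9, since only the C8 enol reaches the non-enolisable aldehyde through a six-membered transition state, and acid avoids a base-induced retro-Michael opening of the C5–C10 bond.

Step 9
Reactants: 13 (4aR,8aS)-3,4a,8,8-tetramethyl-4a,5,6,7,8,8a-hexahydronaphthalen-2(1H)-one
Product: 14 (2S,4aR,8aS)-3,4a,8,8-tetramethyl-1,2,4a,5,6,7,8,8a-octahydronaphthalen-2-ol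
Conditions: NaBH4, CeCl3·7H2O, MeOH, −78 to −20 °C
Reagents that add atoms: none
Why: Luche 1,2-reduction, in which hydride should enter axially on the α face opposite the angular methyl (as in 4-en-3-one steroids) to give the pseudo-equatorial 7β-alcohol.

Step 10
Reactants: 14 (2S,4aR,8aS)-3,4a,8,8-tetramethyl-1,2,4a,5,6,7,8,8a-octahydronaphthalen-2-ol
Product: 16 ethyl 2-[(1S,4aS,8aS)-2,5,5,8a-tetramethyl-1,4,4a,5,6,7,8,8a-octahydronaphthalen-1-yl]acetate, via ketene acetal 15 (not isolated)
Conditions: MeC(OEt)3, EtCO2H (cat.), xylene, 140 °C, EtOH distilled off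
Reagents that add atoms: triethyl orthoacetate, CC(OCC)(OCC)OCC
Why: Johnson–Claisen rearrangement, whose suprafacial [3,3] shift delivers the acetate carbon to C9 on the β face that carried the C7 oxygen, setting C9 (S) and leaving the C7=C8 alkene.

Step 11
Reactants: 16 ethyl 2-[(1S,4aS,8aS)-2,5,5,8a-tetramethyl-1,4,4a,5,6,7,8,8a-octahydronaphthalen-1-yl]acetate
Product: 17 2-[(1S,4aS,8aS)-2,5,5,8a-tetramethyl-1,4,4a,5,6,7,8,8a-octahydronaphthalen-1-yl]ethan-1-ol
Conditions: LiAlH4, Et2O, 0 °C
Reagents that add atoms: none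
Why: Hydride reduction of the ester gives the primary C12 alcohol and leaves the trisubstituted alkene alone.

Step 12
Reactants: 17 2-[(1S,4aS,8aS)-2,5,5,8a-tetramethyl-1,4,4a,5,6,7,8,8a-octahydronaphthalen-1-yl]ethan-1-ol
Product: 18 (4aS,5S,8aS)-5-(2-iodoethyl)-1,1,4a,6-tetramethyl-1,2,3,4,4a,5,8,8a-octahydronaphthalene
Conditions: I2, PPh3, imidazole, CH2Cl2, 0 °C to rt
Reagents that add atoms: iodine, II
Why: Appel-type (Garegg–Samuelsson) iodination of the unhindered primary alcohol under neutral conditions.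

Step 13
Reactants: 18 (4aS,5S,8aS)-5-(2-iodoethyl)-1,1,4a,6-tetramethyl-1,2,3,4,4a,5,8,8a-octahydronaphthalene
Product: 19 (4aS,5S,8aS)-5-(but-3-yn-1-yl)-1,1,4a,6-tetramethyl-1,2,3,4,4a,5,8,8a-octahydronaphthalene
Conditions: HC≡CLi·H2NCH2CH2NH2, DMSO, 15 °C to rt
Reagents that add atoms: lithium acetylide–ethylenediamine complex, [Li+].[C-]#C.NCCN
Why: SN2 alkynylation of the primary iodide adds C13 and C14 as a terminal alkyne.

Step 14
Reactants: 19 (4aS,5S,8aS)-5-(but-3-yn-1-yl)-1,1,4a,6-tetramethyl-1,2,3,4,4a,5,8,8a-octahydronaphthalene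
Product: 22 (2E)-3-methyl-5-[(1S,4aS,8aS)-2,5,5,8a-tetramethyl-1,4,4a,5,6,7,8,8a-octahydronaphthalen-1-yl]pent-2-en-1-ol, via alkenylalane 20 (not isolated), via lithium alanate 21 (not isolated)
Conditions: AlMe3, Cp2ZrCl2 (25 mol%), CH2Cl2, 0 °C to rt; n-BuLi, THF, −78 °C; (CH2O)n, −78 °C to rt
Reagents that add atoms: trimethylaluminium, C[Al](C)C; paraformaldehyde (as formaldehyde), C=O
Why: Negishi zirconium-catalysed carboalumination adds methyl (to C13) and aluminium (to C14) syn across the terminal alkyne, and the alanate is hydroxymethylated with retention, which fixes the 13E alkene.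

Step 15
Reactants: 22 (2E)-3-methyl-5-[(1S,4aS,8aS)-2,5,5,8a-tetramethyl-1,4,4a,5,6,7,8,8a-octahydronaphthalen-1-yl]pent-2-en-1-ol (two equivalents); 23 malonyl dichloride
Product: 24 bis{(2E)-3-methyl-5-[(1S,4aS,8aS)-2,5,5,8a-tetramethyl-1,4,4a,5,6,7,8,8a-octahydronaphthalen-1-yl]pent-2-en-1-yl} propanedioate
Conditions: pyridine, CH2Cl2, 0 °C to rt, slow addition of 23 (0.5 equiv)
Reagents that add atoms: none
Why: Double O-acylation of the primary allylic alcohol by the diacid chloride gives the symmetric malonate; no stereocentre is touched.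

**Compound list**

1 | isobutyronitrile | CC(C)C#N | starting material
2 | 2-(3-chloropropyl)-2-methyl-1,3-dioxolane | CC1(CCCCl)OCCO1 | starting material
3 | 2,2-dimethyl-5-(2-methyl-1,3-dioxolan-2-yl)pentanenitrile | CC1(CCCC(C)(C)C#N)OCCO1 | intermediate
4 | 2,2-dimethyl-6-oxoheptanenitrile | CC(=O)CCCC(C)(C)C#N | intermediate
5 | triethyl phosphonoacetate | CCOC(=O)CP(=O)(OCC)OCC | starting material
6 | ethyl (2E)-7-cyano-3,7-dimethyloct-2-enoate | CCOC(=O)/C=C(\C)CCCC(C)(C)C#N | intermediate
7 | (6E)-8-hydroxy-2,2,6-trimethyloct-6-enal | OC/C=C(\C)CCCC(C)(C)C=O | intermediate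
8 | diethyl (2-oxobutyl)phosphonate | CCC(=O)CP(=O)(OCC)OCC | starting material
9 | (4E,10E)-12-hydroxy-6,6,10-trimethyldodeca-4,10-dien-3-one | CCC(=O)/C=C/C(C)(C)CCC/C(C)=C/CO | intermediate
10 | (4E)-9-[(2R,3R)-3-(hydroxymethyl)-2-methyloxiran-2-yl]-6,6-dimethylnon-4-en-3-one | OC[C@H]1O[C@]1(C)CCCC(C)(C)/C=C/C(=O)CC | intermediate
11 | 1-{(1S,2S)-2-[(1S)-1,2-dihydroxyethyl]-2,6,6-trimethylcyclohexyl}butan-2-one | CCC(=O)C[C@H]1C(C)(C)CCC[C@]1(C)[C@H](O)CO | intermediate
12 | (1S,2S)-1,3,3-trimethyl-2-(2-oxobutyl)cyclohexane-1-carbaldehyde | CCC(=O)C[C@H]1C(C)(C)CCC[C@]1(C)C=O | intermediate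
13 | (4aR,8aS)-3,4a,8,8-tetramethyl-4a,5,6,7,8,8a-hexahydronaphthalen-2(1H)-one | O=C1C[C@H]2C(C)(C)CCC[C@]2(C)C=C1C | intermediate
14 | (2S,4aR,8aS)-3,4a,8,8-tetramethyl-1,2,4a,5,6,7,8,8a-octahydronaphthalen-2-ol | O[C@H]1C[C@H]2C(C)(C)CCC[C@]2(C)C=C1C | intermediate
15 | (2S,4aR,8aS)-2-[(1-ethoxyethenyl)oxy]-3,4a,8,8-tetramethyl-1,2,4a,5,6,7,8,8a-octahydronaphthalene | C=C(OCC)O[C@H]1C[C@H]2C(C)(C)CCC[C@]2(C)C=C1C | intermediate
16 | ethyl 2-[(1S,4aS,8aS)-2,5,5,8a-tetramethyl-1,4,4a,5,6,7,8,8a-octahydronaphthalen-1-yl]acetate | CC1=CC[C@H]2C(C)(C)CCC[C@]2(C)[C@H]1CC(=O)OCC | intermediate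
17 | 2-[(1S,4aS,8aS)-2,5,5,8a-tetramethyl-1,4,4a,5,6,7,8,8a-octahydronaphthalen-1-yl]ethan-1-ol | CC1=CC[C@H]2C(C)(C)CCC[C@]2(C)[C@H]1CCO | intermediate
18 | (4aS,5S,8aS)-5-(2-iodoethyl)-1,1,4a,6-tetramethyl-1,2,3,4,4a,5,8,8a-octahydronaphthalene | CC1=CC[C@H]2C(C)(C)CCC[C@]2(C)[C@H]1CCI | intermediate
19 | (4aS,5S,8aS)-5-(but-3-yn-1-yl)-1,1,4a,6-tetramethyl-1,2,3,4,4a,5,8,8a-octahydronaphthalene | CC1=CC[C@H]2C(C)(C)CCC[C@]2(C)[C@H]1CCC#C | intermediate
20 | dimethyl{(1E)-2-methyl-4-[(1S,4aS,8aS)-2,5,5,8a-tetramethyl-1,4,4a,5,6,7,8,8a-octahydronaphthalen-1-yl]but-1-en-1-yl}alumane | CC1=CC[C@H]2C(C)(C)CCC[C@]2(C)[C@H]1CC/C(C)=C/[Al](C)C | intermediate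
21 | lithium butyl(dimethyl){(1E)-2-methyl-4-[(1S,4aS,8aS)-2,5,5,8a-tetramethyl-1,4,4a,5,6,7,8,8a-octahydronaphthalen-1-yl]but-1-en-1-yl}aluminate | CC1=CC[C@H]2C(C)(C)CCC[C@]2(C)[C@H]1CC/C(C)=C/[Al-](C)(C)CCCC.[Li+] | intermediate
22 | (2E)-3-methyl-5-[(1S,4aS,8aS)-2,5,5,8a-tetramethyl-1,4,4a,5,6,7,8,8a-octahydronaphthalen-1-yl]pent-2-en-1-ol (labda-7,13E-dien-15-ol) | CC1=CC[C@H]2C(C)(C)CCC[C@]2(C)[C@H]1CC/C(C)=C/CO | intermediate
23 | malonyl dichloride | O=C(Cl)CC(Cl)=O | starting material
24 | bis{(2E)-3-methyl-5-[(1S,4aS,8aS)-2,5,5,8a-tetramethyl-1,4,4a,5,6,7,8,8a-octahydronaphthalen-1-yl]pent-2-en-1-yl} propanedioate | CC1=CC[C@H]2C(C)(C)CCC[C@]2(C)[C@H]1CC/C(C)=C/COC(=O)CC(=O)OC/C=C(\C)CC[C@H]1C(C)=CC[C@H]2C(C)(C)CCC[C@]12C | target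

**Totals.** Total step count: 15. Longest linear sequence: 15 steps (1 to 24; step 15 uses two equivalents of 22).

**Steps most likely to fail**

1. Step 6. The 6-exo addition to the neopentyl-type β-carbon may be slower than reduction of the tertiary radical by Cp2TiCl and loss of the titanoxy group (deoxygenation back to the allylic alcohol), or the face selection by C9 may be weak. Fallback, setting out from 10 and coming back at 11: MgBr2·OEt2 in Et2O at −20 °C should open the epoxide at the tertiary carbon to the bromodiol (4E,10S,11R)-10-bromo-11,12-dihydroxy-6,6,10-trimethyldodec-4-en-3-one F1 (the configuration at the bromide carbon is immaterial). Slow addition of Bu3SnH with azobisisobutyronitrile in benzene at 80 °C would then generate the same C10 radical by bromine-atom abstraction in a tin hydride chain, with no reducing metal present, and close ring A to 11.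

2. Step 10. Acid-promoted ionisation of the allylic alcohol or its ketene acetal and loss of water to a ring-B diene may outrun the sigmatropic shift, which has to build a bond on the face of the angular methyl. Fallback, setting out from 14 and coming back at 19: 14 is converted with phenyl isocyanate (pyridine, CH2Cl2) into the N-phenylcarbamate F2. Deprotonation with MeLi, complexation with CuI and addition of 4-(trimethylsilyl)but-3-yn-1-yllithium should then effect a carbamate-directed syn-SN2′ substitution that delivers the four-carbon chain to C9 from the β face and shifts the alkene to C7=C8, giving the silyl alkyne F3. K2CO3 in MeOH removes the silyl group to give 19, so steps 11 to 13 are bypassed.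

3. Step 15. Under base, malonyl dichloride may lose HCl to a chloroketene and oligomerise, leaving incomplete double acylation. Fallback, setting out from 22 and coming back at 24: heating 22 with Meldrum's acid in toluene at 100 °C should give the malonic half ester F4 with loss of acetone. Steglich coupling of F4 with a second equivalent of 22 (dicyclohexylcarbodiimide, 4-dimethylaminopyridine, CH2Cl2, rt) then gives 24.

**Further compounds**

F1 | step 6 | (4E,10S,11R)-10-bromo-11,12-dihydroxy-6,6,10-trimethyldodec-4-en-3-one | OC[C@@H](O)[C@@](C)(Br)CCCC(C)(C)/C=C/C(=O)CC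
F2 | step 10 | (2S,4aR,8aS)-3,4a,8,8-tetramethyl-1,2,4a,5,6,7,8,8a-octahydronaphthalen-2-yl N-phenylcarbamate | O=C(Nc1ccccc1)O[C@H]1C[C@H]2C(C)(C)CCC[C@]2(C)C=C1C
F3 | step 10 | trimethyl{4-[(1S,4aS,8aS)-2,5,5,8a-tetramethyl-1,4,4a,5,6,7,8,8a-octahydronaphthalen-1-yl]but-1-yn-1-yl}silane | CC1=CC[C@H]2C(C)(C)CCC[C@]2(C)[C@H]1CCC#C[Si](C)(C)C
F4 | step 15 | 3-{[(2E)-3-methyl-5-[(1S,4aS,8aS)-2,5,5,8a-tetramethyl-1,4,4a,5,6,7,8,8a-octahydronaphthalen-1-yl]pent-2-en-1-yl]oxy}-3-oxopropanoic acid | CC1=CC[C@H]2C(C)(C)CCC[C@]2(C)[C@H]1CC/C(C)=C/COC(=O)CC(=O)O
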